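In a closed flask the fractions of the charge sum to one at every hour, whether or not each part is read.

all flasks: starting material 20 mM

|  | remark | time |
|---|---|---|
| cedar | the very flask that is asked about, followed so far |  |
| flask |  | 40 h |

cedar run (percent of the starting material charged)

| time / h | target / % | starting material / % |
|---|---|---|
| 0.833 | 26.5 | 28.4 |
| 1.33 | 38.9 | 13.5 |
| 2.00 | 49.0 | 4.7 |
| 3.00 | 54.1 | 1.1 |
| 5.00 | 52.1 | 0.3 |
| 8.00 | 48.2 | 0.2 |
| 12.0 | 48.1 | 0 |

(scatter of a reading: 0.5 percentage points)

* when, up to 40 h, the flask holds most target
* the amount of target, in percent of the starting material charged, at that time
* the first time at which target reaches 16%, in the same percent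

In the cedar run, the 12.0 h reading showed target at 48.1% and starting material at 0%, so 51.9% of the charge stood unread. I took the mean of the last two target readings as the end share, the fraction of the charge that stays target once the flask has stopped changing: 48.2%.

I then solved two extremes. If target relaxed far faster than it was fed, it would track the end share times the fraction consumed and climb to 48.2% without passing it. If target did not relax, it would keep what arrived and never fall. The cedar readings lay between these: target reached 54.1% at 3.00 h, above the end share, and then fell back.

Placing zero slope between the chords on either side of that reading, I committed to a peak at 3.75 h, about as high as that reading. The chord from zero to the earliest reading gave 16% at 0.503 h.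

The forecast differed from me on timing, with 54.4% at 3 h, earlier than my peak, and 16% at 0.55 h, and it read the late stretch as “relaxation to an equilibrium or a stalled loss”.

The flask gave 54.1% at 3.47 h and reached 16% at 0.488 h.

    starting material → target (k = 0.288 h⁻¹)
    starting material ⇌ intermediate A (K = 40.8, k = 0.891 h⁻¹)
    intermediate A → target (k = 0.575 h⁻¹)
    target ⇌ isomer of the product (K = 1.10, k = 0.345 h⁻¹)
    intermediate B → target (k = 1.10 h⁻¹)
    starting material → intermediate B (k = 0.337 h⁻¹)

Target and isomer of the product relax with a half-life of 1.05 h by that step alone, short against the 40 h allowed. At 40.0 h the flask held 47.6% target and 52.4% isomer of the product, the thermodynamic end of kinetic against thermodynamic control, while its peak had stood 6.5 percentage points above that amount of target. Carried to the neighbouring flask, charged with 5.0 mM of starting material, 48.2% was my end share, and that flask peaked at 54.1% and ended at 47.6%.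

(The earlier runs and the new flask are calculated on assumed constants; noise was put on by code.)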